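All runs are calculated for an exercise; the scatter is artificial.

At the first beta reading, 0.500 h in, the homo dimer stood at 26.3% and the target at 0.5%, so substrate was already pairing into homo dimer while the target lagged.

| setting | theta | beta | alpha | noon | summer | autumn | midnight |
|---|---|---|---|---|---|---|---|
| substrate | 34 mM | 17 mM | 26 mM | 34 mM (fed, over 2.5 h) | 34 mM | 34 mM | 34 mM |
| reagent | 4 equiv | 4 equiv | 4 equiv | 4.00 equiv | 4.00 equiv (fed, over 2.5 h) | 4.00 equiv | 4.00 equiv (in portions, 4, over 2.5 h) |
| temperature | −15 °C | 0 °C | −15 °C | 0 °C |  | 0 °C | 0 °C |
| remark | run made earlier | run made earlier | run made earlier | all else is in the flask from the start; the feed brings no volume worth counting | the addition at −30 °C, then warmed to 0 °C; the feed brings no volume worth counting | everything together at the start | first portion at the start, last at 2.5 h |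
| time |  |  |  | 4.0 h | 4.0 h | 4.0 h | 4.0 h |

- theta (time / h: homo dimer / %, target / %): 1.00: 27.3, 1.7; 3.00: 40.2, 53.6; 5.00: 40.1, 51.5; 8.00: 39.9, 46.2
- beta (time / h: homo dimer / %, target / %): 0.500: 26.3, 0.5; 1.33: 47.7, 2.4; 2.50: 60.2, 12.9; 4.00: 61.6, 22.1
- alpha (time / h: homo dimer / %, target / %): 0.667: 16.1, 0; 1.33: 28.2, 1.2; 3.00: 44.3, 14.0; 8.00: 46.8, 43.3

(standard deviation of a reading: 0.3 percentage points)

- in percentages every species weighs as the substrate in it: one homo dimer counts as two

- the flask with the highest amount of homo dimer, in percent of the substrate charged ("all alike" if they lie within 1.5 percentage points) (noon / summer / autumn / midnight / all alike)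
- final homo dimer, as a percentage of the substrate charged, in noon
- final homo dimer, as a percentage of the substrate charged, in summer
- final homo dimer, as a percentage of the substrate charged, in autumn
- final homo dimer, as a percentage of the substrate charged, in midnight

With substrate going two at a turn, the fraction left after n first half-lives is one over one plus n. Beta's first reading, scaled to the full charge, gave a first half-life of 0.683 h at 0 °C.

The target came after an induction period, and I took its growth to follow reagent times substrate, summed over time. With substrate falling this way, that sum goes as reagent times the rise in ln(one plus n), since charge times half-life stays the same at one temperature. I counted reagent in equivalents of this flask's charge. The plateau readings gave 1.91 in beta, 1.93 in alpha and 2.06 in theta, so I carried beta's figure as the switch dose, though alpha and theta ran at −15 °C.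

I bounded midnight. From above, with no target by 4.0 h, its homo dimer reaches 85.4%. From below, midnight holds 1.00 at first against autumn's 4.00 equiv, and I reckoned that autumn, with its whole charge at the start, reaches the dose at 38.0%. To tighten this, I stepped through the portions, one every 0.833 h. After two intervals I reckoned midnight at 1.67, less than the dose, so I put its switch in the third interval, at 73.2% on the beta dose and 74.4% on the theta dose. Noon and summer I did not step through, since theta, beta and alpha show neither a feed nor −30 °C.

The forecast chose midnight but put it at 48%, within 36% to 62%, below my figure, with noon at 22%, summer at 42% and autumn at 44%: “Portioned reagent probably delays the target path, giving slightly more dimer”.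

Midnight gave 73.4%, above noon's 17.3%, summer's 47.7% and autumn's 41.1%.

    substrate + reagent + target → 2 target (k = 70.0 M⁻² min⁻¹, Ea = 49.0 kJ mol⁻¹)
    substrate + reagent → target (k = 5.20 × 10⁻⁴ M⁻¹ min⁻¹, Ea = 65.0 kJ mol⁻¹)
    target ⇌ isomer of the product (K = 0.750, k = 0.00800 min⁻¹, Ea = 88.0 kJ mol⁻¹, ΔH = −31.0 kJ mol⁻¹)
    2 substrate → homo dimer (k = 0.350 M⁻¹ min⁻¹, Ea = 52.0 kJ mol⁻¹)
    (constants at 0 °C)

Read back through the same steps, midnight's 73.4% is a dose of 1.94, above beta's value and below theta's. For the neighbouring midnight flask with 20 mM of substrate I reckoned a first half-life of 1.16 h. Its steps gather 1.99 by 4.0 h, again between the two. That neighbour ends with homo dimer at 74.8%, target at 6.76% and substrate still at 16.5%.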